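A flattening progress curve is easily taken for a spent reagent, and that count is then carried to a warmer flask without asking how fast the product forms there.

| flask | starting material | partner | protic impurity | temperature | remark | time |
|---|---|---|---|---|---|---|
| epsilon | 0.0020 M | 3 mM | 1.3 mM | −20 °C | run made earlier |  |
| gamma | 0.0020 M | 3 mM | 3 mM | 5 °C | run made earlier |  |
| summer | 0.0020 M | 3.00 mM | 2.00 mM | −15 °C |  | 4.0 min |
| noon | 0.0020 M | 3.00 mM | 2.00 mM |  | at −15 °C until 2.0 min, from then on at 25 °C | 4.0 min |
| spring | 0.0020 M | 3.00 mM | 2.00 mM | 5 °C |  | 4.0 min |
| dawn | 0.0020 M | 3.00 mM | 2.00 mM | 25 °C |  | 4.0 min |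

epsilon run (percent of the starting material charged)

| time / min | target / % | starting material / % |
|---|---|---|
| 0.667 | 0 | 80 |
| 1.33 | 2 | 66 |
| 2.00 | 4 | 53 |
| 2.50 | 4 | 46 |
| 3.00 | 4 | 44 |

gamma run (percent of the starting material charged)

| time / s | target / % | starting material / % |
|---|---|---|
| 10.0 | 0 | 44 |
| 20.0 | 8 | 23 |
| 30.0 | 13 | 13 |
| 60.0 | 24 | 2 |

(readings scatter by 1.5 percentage points)

1. the flask with the highest amount of target, in percent of the starting material charged ("all alike" if they lie within 1.5 percentage points) (summer / noon / spring / dawn / all alike)
2. final target, as a percentage of the starting material charged, in summer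
3. final target, as a percentage of the starting material charged, in noon
4. final target, as a percentage of the starting material charged, in spring
5. final target, as a percentage of the starting material charged, in dawn



Two colleagues read these runs differently. The first counts equivalents: in the epsilon run, starting material lost plus target comes to 1.20 mM, close to the 1.3 mM of protic impurity charged, so she holds that each flask halts when its impurity is consumed.

The second points to gamma, where target rose from 13% to 24% while starting material fell from 13% to 2%, so he reads a rate from the progress curve instead. His number for gamma is 4.17 min: this is the filling time τ, the time in which target, at its average pace up to the last reading, would equal the whole charge of starting material. Epsilon gives 75.0 min, from a reading of 4% with a scatter of 1.5 percentage points, so this τ is rough.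

He assumes a constant factor per degree between the two runs and sets aside their different impurity charges. At −15 °C, this gives 42.1 min, so summer should hold about 9.51% after 4.0 min. For spring, the pace of gamma allows 95.9% in that time, so pace does not hold that flask down. Gamma carried more impurity than spring and still reached 24%, so he expects spring above that figure and above summer. He leaves noon and dawn open, because his extrapolated τ of 0.413 min at 25 °C is far shorter than the asked time and so gives no figure.

The forecast, on the first view that "everything stops when it runs out", names summer as highest, with 14.5% in summer, 11.5% in noon, 12.5% in spring and 9% in dawn.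

The simulation gives 11.6% in summer, 20.0% in noon, 39.3% in spring and 23.6% in dawn, so spring stands highest.

    open intermediate + second intermediate → target (k = 82.2 L mol⁻¹ s⁻¹, Ea = 45.0 kJ mol⁻¹)
    partner → second intermediate (k = 0.0140 s⁻¹, Ea = 73.0 kJ mol⁻¹)
    starting material ⇌ open intermediate (K = 2.04, k = 0.0322 s⁻¹, Ea = 66.0 kJ mol⁻¹, ΔH = −69.0 kJ mol⁻¹)
    second intermediate → decomposed reagent (k = 0.00140 s⁻¹, Ea = 75.0 kJ mol⁻¹)
    2 second intermediate → homo product (k = 104 L mol⁻¹ s⁻¹, Ea = 38.0 kJ mol⁻¹)
    starting material + protic impurity → quenched substrate (k = 20.0 L mol⁻¹ s⁻¹, Ea = 42.0 kJ mol⁻¹)
    (constants at 5 °C)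

Spring's level takes 1.64 min at gamma's τ, less than the asked 4.0 min, but 16.5 min at summer's τ, more than the asked time. Summer stands at 11.6% against the reckoned 9.51%, and reaches 35.0% after 40.0 min. The stopping view holds in dawn in that target reads 23.6% at 4.00 min and 23.6% at 40.0 min, but at 4.00 min starting material, the limiting reagent of the charge, is down to 0.0257%, partner, the first charge to run out there, is at 0%, and 24% of the protic impurity remains. For the repeat of spring at −20 °C, epsilon's τ gives 5.33%, and that flask holds 4.88%.

The runs are simulated for substances that don't exist; noise was put on by code.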